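Ring A, the butyryl-bearing trione ring (C1 = ring C=O between the two substituted carbons, C2 carries butyryl, C4 is CMe2, C6 carries the CH2 bridge), is opened at its C2–C3 bond. It is a cyclised tetraketide whose quaternary C4 forbids aromatisation, so it is carried as a linear 3,5,7-triketo ester and closed by a biomimetic Claisen (Dieckmann) condensation. In the same operation the only nucleophilic carbon thus created, C6, captures an o-quinone methide released from the aminomethyl arm of a ring B–CH2–ring C fragment, giving the target. Rings B (central arene) and C (propionyl trione ring) come from commercial acylphloroglucinols; ring A is the only ring the route closes.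

Key step: step 5

Assumption: compounds 1, 3, 7 and 8 are purchased. All trione rings are written in the dienol tautomer of the target SMILES (the tautomers interconvert). The target has no stereocentre, so no step has to set configuration.

Step 1
Reactants: 1 flopropione [1-(2,4,6-trihydroxyphenyl)propan-1-one]
Product: 2 propionylfilicinic acid [3,5-dihydroxy-4,4-dimethyl-2-propanoylcyclohexa-2,5-dien-1-one; ring C]
Conditions: NaOMe, MeI (2.2 equiv), MeOH, 0 °C to rt; aq. HCl
Reagents that add atoms: iodomethane, CI
Why: Dearomative geminal C-methylation of the phloroglucinol polyanion, the standard entry to acylfilicinic acids; the second methyl group enters at the carbon already methylated, and the resulting vinylogous acid anion resists further alkylation.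

Step 2
Reactants: 3 phlorobutyrophenone [1-(2,4,6-trihydroxyphenyl)butan-1-one; ring B]
Product: 4 bis-Mannich base 1-{3,5-bis[(dimethylamino)methyl]-2,4,6-trihydroxyphenyl}butan-1-one
Conditions: aq. CH2O (2.2 equiv), aq. Me2NH (2.2 equiv), EtOH, 0 °C to rt
Reagents that add atoms: formaldehyde, C=O; dimethylamine, CNC
Why: Double phenolic Mannich reaction at the two equivalent free positions of the electron-rich arene; the product has no ring CH left and therefore cannot condense with itself.

Step 3
Reactants: 2 propionylfilicinic acid; 4 bis-Mannich base (3 equiv)
Product: 6 ring C–CH2–ring B dimer that keeps one CH2NMe2 arm, via aminomethyl quinone methide 5 (not isolated)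
Conditions: 1,4-dioxane, 70 °C, N2 stream
Reagents that add atoms: none
Why: Mannich-base alkylation: loss of dimethylamine from 4 should give o-quinone methide 5, which C6 of 2 (its only carbon nucleophile) traps by Michael addition with rearomatisation, while the excess of 4 should hold the substitution at one arm.

Step 4
Reactants: 7 heptane-2,4-dione; 8 dimethyl 2,2-dimethylmalonate (1.5 equiv)
Product: 9 methyl 2,2-dimethyl-3,5,7-trioxodecanoate
Conditions: LiN(i-Pr)2 (3 equiv), THF, −78 to 0 °C; 8, −20 °C; cold aq. HCl
Reagents that add atoms: none
Why: Crossed Claisen acylation of a β-diketone dianion: the second deprotonation of 7 is expected at the methyl group, and this terminal carbanion attacks one ester group of the non-enolisable 8; the triketo ester is held as its polyanion until the cold quench, so it should not cyclise.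

Step 5
Reactants: 9 methyl 2,2-dimethyl-3,5,7-trioxodecanoate; 6 aminomethyl dimer
Product: 12 filixic acid PBB (target), via butyrylfilicinic acid 10 (not isolated), via bridged quinone methide 11 (not isolated)
Conditions: 9, NaOMe (3 equiv), MeOH, 0 to 50 °C; evaporate; then AcOH (to about pH 5), 6, 1,4-dioxane, 70 °C
Reagents that add atoms: none
Why: NaOMe turns 9 into its bis-enolate, and the enolate carbon between the C5 and C7 ketones (C2 of ring A) attacks the ester carbonyl C1 (C3 of ring A) in a 6-exo-trig Dieckmann condensation, the laboratory counterpart of the polyketide Claisen ring closure; loss of methoxide gives the strongly acidic trione 10 as its stable enolate, which makes the closure irreversible. It is the only Claisen mode open to a doubly activated carbon, because the other enolate carbon could close only a four-membered ring, the CMe2 carbon cannot enolise or aromatise, and O-acylation to the enol lactone is reversible under methoxide. No stereocentre is formed. After buffering, 6 loses dimethylamine to the ring B o-quinone methide 11, and C6 of 10 adds in a Michael reaction with rearomatisation, the known Mannich-base route to methylene-bridged acylphloroglucinols. Regiochemistry rests on the order of events: the quinone methide is offered only after ring closure, when C2 is fully substituted and C6 is the single nucleophilic carbon. Neither 6 nor 12 has a free nucleophilic CH, so oligomers cannot form.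

Compound list
1 | flopropione, 1-(2,4,6-trihydroxyphenyl)propan-1-one | CCC(=O)c1c(O)cc(O)cc1O | starting material
2 | propionylfilicinic acid, 3,5-dihydroxy-4,4-dimethyl-2-propanoylcyclohexa-2,5-dien-1-one (ring C) | CCC(=O)C1=C(O)C(C)(C)C(O)=CC1=O | intermediate
3 | phlorobutyrophenone, 1-(2,4,6-trihydroxyphenyl)butan-1-one (ring B) | CCCC(=O)c1c(O)cc(O)cc1O | starting material
4 | 1-{3,5-bis[(dimethylamino)methyl]-2,4,6-trihydroxyphenyl}butan-1-one | CCCC(=O)c1c(O)c(CN(C)C)c(O)c(CN(C)C)c1O | intermediate
5 | o-quinone methide from 4: 2-butanoyl-4-[(dimethylamino)methyl]-3,5-dihydroxy-6-methylidenecyclohexa-2,4-dien-1-one (formed in the flask) | CCCC(=O)C1=C(O)C(CN(C)C)=C(O)C(=C)C1=O | intermediate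
6 | ring B bearing butanoyl, one CH2NMe2 arm and one CH2 bridge to C6 of propionylfilicinic acid | CCCC(=O)c1c(O)c(CN(C)C)c(O)c(CC2=C(O)C(C)(C)C(O)=C(C(=O)CC)C2=O)c1O | intermediate
7 | heptane-2,4-dione | CCCC(=O)CC(C)=O | starting material
8 | dimethyl 2,2-dimethylmalonate | COC(=O)C(C)(C)C(=O)OC | starting material
9 | methyl 2,2-dimethyl-3,5,7-trioxodecanoate | CCCC(=O)CC(=O)CC(=O)C(C)(C)C(=O)OC | intermediate
10 | butyrylfilicinic acid, 2-butanoyl-3,5-dihydroxy-4,4-dimethylcyclohexa-2,5-dien-1-one (ring A, formed in the flask as its sodium enolate) | CCCC(=O)C1=C(O)C(C)(C)C(O)=CC1=O | intermediate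
11 | o-quinone methide from 6: the CH2NMe2 arm replaced by an exocyclic methylidene on a ring B dienone (formed in the flask) | CCCC(=O)C1=C(O)C(CC2=C(O)C(C)(C)C(O)=C(C(=O)CC)C2=O)=C(O)C(=C)C1=O | intermediate
12 | filixic acid PBB: butanoylphloroglucinol (ring B) bridged by CH2 groups to C6 of butyrylfilicinic acid (ring A) and to C6 of propionylfilicinic acid (ring C); achiral | CCCC(=O)C1=C(O)C(C)(C)C(O)=C(Cc2c(O)c(CC3=C(O)C(C)(C)C(O)=C(C(=O)CC)C3=O)c(O)c(C(=O)CCC)c2O)C1=O | target

Total step count: 5. Longest linear sequence: 3 steps (1 → 2 → 6 → 12, or 3 → 4 → 6 → 12).

Steps most likely to fail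

Step 5. If the Claisen closure is incomplete when 6 is added, open-chain enolate carbons of 9 would be alkylated, and the advanced fragment 6 could be degraded by carried-over methoxide or by retro-Michael scrambling of its bridge during the heated one-pot sequence. The fallback sets out from 9, 4 and 2 and comes back at 12. Compound 9 is cyclised alone (NaOMe, MeOH; aq. HCl) and 10 is isolated and purified. Compound 10 is then heated with the linchpin 4 (3 equiv, 1,4-dioxane, 70 °C) to give the ring A–CH2–ring B aminomethyl dimer F1 by the same elimination–addition as in step 3. Finally F1 and the robust, readily available 2 are heated in 1,4-dioxane to give 12. Ring closure and union are thus separated, the last union uses an inexpensive partner, and ring A remains the only ring closed.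

Step 3. Both arms of 4 may be substituted, and the quinone methide may condense with itself. The fallback sets out from 2 and 3, comes back at 6, and reverses the polarity. Compound 2 and dimethylmethylideneammonium iodide (MeCN, 0 °C) should give the Mannich base of propionylfilicinic acid F2. With NaOAc at rt in the presence of 3 (4 equiv), F2 loses dimethylamine and the arene of 3 adds at the liberated methylene carbon (Friedel–Crafts-type Michael addition) to give the amine-free ring C–CH2–ring B dimer F3. Aminomethylation of the one remaining ring B position of F3 with the same iminium salt gives 6.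

Step 4. Proton transfer may outrun acylation, both ester groups of 8 may be attacked, and some deprotonation may occur on the propyl side of 7. The fallback sets out from 7 and comes back at 9. Compound 7 is converted (Me3SiOTf, Et3N, Et2O, 0 °C) into the bis(trimethylsilyl) dienol ether (3Z)-2,4-bis(trimethylsilyloxy)hepta-1,3-diene F4. F4 is C-acylated at its terminal CH2 by methyl 3-chloro-2,2-dimethyl-3-oxopropanoate (COC(=O)C(C)(C)C(Cl)=O; CH2Cl2, −78 °C to rt; aqueous work-up). This is a neutral, Mukaiyama-type Claisen acylation with a mono acyl chloride in place of the dianion and the diester.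

Further compounds
F1 | step 5 | ring B bearing butanoyl, one CH2NMe2 arm and one CH2 bridge to C6 of butyrylfilicinic acid | CCCC(=O)C1=C(O)C(C)(C)C(O)=C(Cc2c(O)c(CN(C)C)c(O)c(C(=O)CCC)c2O)C1=O
F2 | step 3 | 6-[(dimethylamino)methyl]-3,5-dihydroxy-4,4-dimethyl-2-propanoylcyclohexa-2,5-dien-1-one | CCC(=O)C1=C(O)C(C)(C)C(O)=C(CN(C)C)C1=O
F3 | step 3 | butanoylphloroglucinol bridged by one CH2 to C6 of propionylfilicinic acid, other ring position free | CCC(=O)C1=C(O)C(C)(C)C(O)=C(Cc2c(O)cc(O)c(C(=O)CCC)c2O)C1=O
F4 | step 4 | (3Z)-2,4-bis(trimethylsilyloxy)hepta-1,3-diene | CCC/C(O[Si](C)(C)C)=C/C(=C)O[Si](C)(C)C
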